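**Retrosynthetic overview**
1. Only ring A (the tetrabromocatechol ring) is built; ring B is bought intact. The bond between the two oxygen-bearing carbons of ring A is closed from hexanedial 1 by a carbene-generated acyl anion (Breslow intermediate) adding to the second aldehyde, giving ketol 2.
2. In the same pot Br2 carries 2 through dione 3 and 3,6-dibromocatechol 4 to tetrabromocatechol 5. Every ring CH ends as CBr, so regiochemistry is not an issue.
3. Ring B: 1-bromo-2-iodobenzene 6 and 1,3,5-trimethoxybenzene 7 are joined through the Koser-type iodane 8 to the aryl(trimethoxyphenyl)iodonium tosylate 9.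
4. The diaryl ether C–O bond is made last: 5 + 9 give target 10. All bromines of ring A are in place before the ether is formed, so ring B never meets Br2.

Assumption: the target has no stereocentre (it is achiral), so no stereocontrol is needed; hexanedial (CAS 1072-21-5) is taken as a catalogue chemical and distilled before use.

**Step 1**
Reactants: 1 hexanedial (adipaldehyde)
Product: 5 3,4,5,6-tetrabromobenzene-1,2-diol, via 2-hydroxycyclohexanone 2 (not isolated), via cyclohexane-1,2-dione 3 (not isolated), via 3,6-dibromobenzene-1,2-diol 4 (not isolated)
Conditions: (i) 3-benzyl-5-(2-hydroxyethyl)-4-methylthiazolium chloride (10 mol%), Et3N (30 mol%), EtOH (0.05 M, slow addition of 1), 80 °C, N2; evaporate; (ii) Br2 (7 equiv), dry AcOH, 20 → 80 °C; aq NaHSO3 work-up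
Reagents that add atoms: bromine, BrBr
Why: Proposed new method: the thiazolium carbene turns one CHO of 1 into a nucleophilic Breslow (acyl-anion) intermediate that adds 6-exo to the other CHO (intramolecular benzoin/acyloin cyclisation), and the crude ketol 2 is then, in a one-pot sequence that is not precedented as such, oxidised by Br2 through its enediol to 3, α-brominated/dehydrobrominated/tautomerised to 4 and brominated at the two remaining CH positions by electrophilic aromatic substitution; the closest known reaction types are the thiazolium-catalysed acyloin cyclisation of dialdehydes, the bromination–aromatisation of cyclohexane-1,2-dione to 3,6-dibromocatechol and the perbromination of catechol, and the racemic centre of 2 is destroyed on oxidation.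

**Step 2**
Reactants: 6 1-bromo-2-iodobenzene; 7 1,3,5-trimethoxybenzene
Product: 9 (2-bromophenyl)(2,4,6-trimethoxyphenyl)iodonium 4-methylbenzenesulfonate, via 1-bromo-2-[hydroxy(tosyloxy)iodo]benzene 8 (not isolated)
Conditions: mCPBA (1.05 equiv), TsOH·H2O (1.05 equiv), MeCN, 77 °C, 30 min; then 7 (1.05 equiv), 77 °C, 10 min; Et2O trituration
Reagents that add atoms: p-toluenesulfonic acid monohydrate, Cc1ccc(cc1)S(=O)(=O)O.O; mCPBA, OOC(=O)c1cccc(Cl)c1 (its oxygen is carried only in 8 and leaves as water when 9 forms)
Why: Oxidation of the aryl iodide to a Koser-type iodine(III) reagent followed by electrophilic aromatic substitution of the very electron-rich arene 7 at iodine is the standard one-pot diaryliodonium salt synthesis, and the aryl C–Br bond is inert to peracid and acid.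

**Step 3**
Reactants: 5 3,4,5,6-tetrabromobenzene-1,2-diol; 9 (2-bromophenyl)(2,4,6-trimethoxyphenyl)iodonium 4-methylbenzenesulfonate
Product: 10 3,4,5,6-tetrabromo-2-(2-bromophenoxy)phenol
Conditions: 5 (1.2 equiv), t-BuOK (1.0 equiv), THF, 0 °C, 15 min; then 9 (1.0 equiv), 0 → 40 °C, N2, dark
Reagents that add atoms: none
Why: Metal-free O-arylation of a phenoxide with a diaryliodonium salt (ligand exchange at iodine, then ligand coupling) transfers the electron-poorer, ortho-substituted 2-bromophenyl group while trimethoxyphenyl stays on iodine; 5 is symmetrical, so either oxygen gives the same ether, and limiting base to one equivalent keeps the neutral product from being arylated a second time.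

**Compound list**
1 | hexanedial (adipaldehyde) | O=CCCCCC=O | starting material
2 | 2-hydroxycyclohexanone (racemic, centre destroyed in the same pot) | O=C1CCCCC1O | intermediate
3 | cyclohexane-1,2-dione | O=C1CCCCC1=O | intermediate
4 | 3,6-dibromobenzene-1,2-diol | Oc1c(Br)ccc(Br)c1O | intermediate
5 | 3,4,5,6-tetrabromobenzene-1,2-diol (tetrabromocatechol) | Oc1c(O)c(Br)c(Br)c(Br)c1Br | intermediate
6 | 1-bromo-2-iodobenzene | Brc1ccccc1I | starting material
7 | 1,3,5-trimethoxybenzene | COc1cc(OC)cc(OC)c1 | starting material
8 | 1-bromo-2-[hydroxy(tosyloxy)iodo]benzene | Cc1ccc(cc1)S(=O)(=O)OI(O)c1ccccc1Br | intermediate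
9 | (2-bromophenyl)(2,4,6-trimethoxyphenyl)iodonium 4-methylbenzenesulfonate | COc1cc(OC)c([I+]c2ccccc2Br)c(OC)c1.Cc1ccc(cc1)S(=O)(=O)[O-] | intermediate
10 | 3,4,5,6-tetrabromo-2-(2-bromophenoxy)phenol (achiral) | Oc1c(Br)c(Br)c(Br)c(Br)c1Oc1ccccc1Br | target

**Totals**
Total step count: 3. Longest linear sequence: 2 steps (1 → 5 → 10, or 6 → 9 → 10).

**Steps most likely to fail, with fallbacks**

Step 1 (highest risk). The carbene cyclisation competes with intramolecular aldol condensation and oligomerisation of 1, and the one-pot oxidative perbromination may give mixtures. The fallback sets out from 1 and comes back to the route at 3. The ring bond is made instead by reductive ketyl coupling: 1 with SmI2 (2.2 equiv) and t-BuOH in THF at −78 → 20 °C undergoes intramolecular pinacol coupling to cis-cyclohexane-1,2-diol F1 (any trans isomer is equally usable). A double Swern oxidation (DMSO, (COCl)2, Et3N, CH2Cl2, −78 °C) converts this to 3, which is then isolated and brominated on its own with Br2 in AcOH at 20 → 80 °C to give 5.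

Step 3. The risks are diarylation of the catechol, low nucleophilicity of the hindered, electron-poor phenoxide, and redox side reactions of a free catechol with iodine(III). The fallback sets out from 5 and comes back at 10. The catechol is first desymmetrised so that only one OH is available: 5 with MeI (1.0 equiv) and Li2CO3 in DMF at 40 °C gives 2,3,4,5-tetrabromo-6-methoxyphenol F2. Its phenoxide (t-BuOK, THF) is arylated with 9 at 40 °C to give 1,2,3,4-tetrabromo-5-(2-bromophenoxy)-6-methoxybenzene F3. BBr3 in CH2Cl2 at −78 → 20 °C then cleaves only the methyl ether and gives 10.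

Step 2. The risks are incomplete oxidation of the ortho-substituted iodide and over-oxidation of 7, giving an impure salt. The fallback sets out from 6 (together with 5) and comes back at 10. It drops hypervalent iodine altogether in favour of a copper-catalysed Ullmann ether synthesis: 6 and 5 (1.5 equiv) with CuI (20 mol%), picolinic acid (40 mol%) and K3PO4 in DMSO at 80 °C under N2, where the C–I bond of 6 reacts well before any C–Br bond. This detour makes no new compound (F0). The temperature must stay low so that the product does not close to a dibenzodioxin.

**Further compounds**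
F1 | step 1 | cis-cyclohexane-1,2-diol | O[C@@H]1CCCC[C@@H]1O
F2 | step 3 | 2,3,4,5-tetrabromo-6-methoxyphenol | COc1c(O)c(Br)c(Br)c(Br)c1Br
F3 | step 3 | 1,2,3,4-tetrabromo-5-(2-bromophenoxy)-6-methoxybenzene | COc1c(Oc2ccccc2Br)c(Br)c(Br)c(Br)c1Br
F0 | step 2 | none | none
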